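**Plan**

- Retrosynthesis: the five MOM ethers come off last. C3 is then taken out of the pyranone ring (O1–C2–C3–C4–C4a–C8a): the chromanone is traced to a 2-aryl-2-(iodomethyl)benzofuran-3(2H)-one, whose five-membered ring O1–C2–C4(=O)–C4a–C8a is enlarged by a radical 1,2-acyl shift. That ketone is cut at C4–C4a (Friedel–Crafts) and O1–C2 (Mitsunobu) into a pentasubstituted phenol and a B-ring mandelate.
- Feature used: C4 is an aryl ketone next to C2, and C2 carries the ring oxygen O1 and the 2,4,6-trioxygenated aryl ring. A CH2 radical on C2 can therefore add to C4=O, and the ring-enlarged C2 radical is benzylic and oxygen-stabilised.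
- Forward order: A ring first (lavandulyl chain grown from the formyl carbon of 2,4,6-trihydroxybenzaldehyde, prenyl by directed metalation between two MOM ethers), then ether union with the B ring, closure of the five-membered ring by acylation, ring expansion 5→6, resolution, deprotection.
- Stereochemistry: the lavandulyl centre (R) comes from an Evans enolate prenylation directed by (R)-4-benzyloxazolidin-2-one. C2 (S) is not controlled in the ring expansion; it comes from a catalyst-controlled kinetic resolution of the C2 epimers by asymmetric transfer hydrogenation.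

Key step: step 18

Abbreviations: MOM = methoxymethyl (MOMO = methoxymethoxy); TIPS = triisopropylsilyl (TIPSO = triisopropylsilyloxy); prenyl = 3-methylbut-2-en-1-yl; (R)-lavandulyl = (2R)-5-methyl-2-(prop-1-en-2-yl)hex-4-en-1-yl.

Remark on the chemistry: step 18 is expected to give both C2 epimers in similar amounts, so the resolution in step 19 can deliver at most about half of the material. C2 of the free polyphenol can epimerise by ring opening, so the MOM groups are removed last and under mild acid.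

**Route**

Step 1
Reactants: 1 2,4,6-trihydroxybenzaldehyde
Product: 2 2-hydroxy-4,6-bis(MOMO)benzaldehyde
Conditions: MOMCl (2.1 equiv), i-Pr2NEt, CH2Cl2, 0 °C to rt
Reagents that add atoms: chloromethyl methyl ether, COCCl
Why: Williamson-type acetal formation stops after two alkylations because the 2-OH is hydrogen-bonded to the formyl group, and this free oxygen is thereby marked as the future O1.

Step 2
Reactants: 2 2-hydroxy-4,6-bis(MOMO)benzaldehyde
Product: 3 2,4-bis(MOMO)-6-(TIPSO)benzaldehyde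
Conditions: TIPSOTf, 2,6-lutidine, CH2Cl2, 0 °C
Reagents that add atoms: triisopropylsilyl trifluoromethanesulfonate, CC(C)[Si](OS(=O)(=O)C(F)(F)F)(C(C)C)C(C)C
Why: Silylation of the chelated phenol gives a bulky, non-directing ether that survives bases and organometallics and leaves the later lithiation to the two MOM ethers.

Step 3
Reactants: 3 2,4-bis(MOMO)-6-(TIPSO)benzaldehyde
Product: 4 benzyl (E)-3-[2,4-bis(MOMO)-6-(TIPSO)phenyl]prop-2-enoate
Conditions: Ph3P=CHCO2Bn, toluene, 90 °C
Reagents that add atoms: benzyl (triphenylphosphoranylidene)acetate, O=C(OCc1ccccc1)C=P(c1ccccc1)(c1ccccc1)c1ccccc1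
Why: Wittig olefination with a stabilised ylide adds the two carbons that will carry the lavandulyl stereocentre.

Step 4
Reactants: 4 benzyl (E)-3-[2,4-bis(MOMO)-6-(TIPSO)phenyl]prop-2-enoate
Product: 5 3-[2,4-bis(MOMO)-6-(TIPSO)phenyl]propanoic acid
Conditions: H2 (1 atm), 10% Pd/C, EtOAc, rt
Reagents that add atoms: none
Why: Catalytic hydrogenation saturates the cinnamate and hydrogenolyses the benzyl ester in one operation, while aryl MOM and TIPS ethers are inert.

Step 5
Reactants: 5 3-[2,4-bis(MOMO)-6-(TIPSO)phenyl]propanoic acid; 6 (R)-4-benzyl-1,3-oxazolidin-2-one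
Product: 8 (R)-4-benzyl-3-{3-[2,4-bis(MOMO)-6-(TIPSO)phenyl]propanoyl}-1,3-oxazolidin-2-one, via mixed pivalic anhydride 7 (not isolated)
Conditions: PivCl, Et3N, THF, −20 °C; then 6, LiCl, −20 °C to rt
Reagents that add atoms: none
Why: N-acylation of the Evans auxiliary through the mixed anhydride is the standard mild entry to the imide.

Step 6
Reactants: 8 (R)-4-benzyl-3-{3-[2,4-bis(MOMO)-6-(TIPSO)phenyl]propanoyl}-1,3-oxazolidin-2-one
Product: 9 (R)-4-benzyl-3-[(2R)-2-{[2,4-bis(MOMO)-6-(TIPSO)phenyl]methyl}-5-methylhex-4-enoyl]-1,3-oxazolidin-2-one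
Conditions: NaHMDS, THF, −78 °C; prenyl bromide, −78 to −40 °C
Reagents that add atoms: 1-bromo-3-methylbut-2-ene, CC(C)=CCBr
Why: Evans asymmetric alkylation, in which the chelated sodium Z-enolate is prenylated on the face away from the 4-benzyl group, should set the lavandulyl stereocentre (2R here, R in the target).

Step 7
Reactants: 9 (R)-4-benzyl-3-[(2R)-2-{[2,4-bis(MOMO)-6-(TIPSO)phenyl]methyl}-5-methylhex-4-enoyl]-1,3-oxazolidin-2-one
Product: 10 (2R)-2-{[2,4-bis(MOMO)-6-(TIPSO)phenyl]methyl}-N-methoxy-N,5-dimethylhex-4-enamide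
Conditions: MeNHOMe, AlMe3, CH2Cl2, 0 °C to rt
Reagents that add atoms: N,O-dimethylhydroxylamine, CNOC
Why: Aluminium-amide transamidation (Weinreb) cleaves the auxiliary at the exocyclic carbonyl without touching the α-stereocentre.

Step 8
Reactants: 10 (2R)-2-{[2,4-bis(MOMO)-6-(TIPSO)phenyl]methyl}-N-methoxy-N,5-dimethylhex-4-enamide
Product: 11 (3R)-3-{[2,4-bis(MOMO)-6-(TIPSO)phenyl]methyl}-6-methylhept-5-en-2-one
Conditions: MeMgBr, THF, 0 °C
Reagents that add atoms: methylmagnesium bromide, C[Mg]Br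
Why: Weinreb ketone synthesis, in which the chelated tetrahedral intermediate prevents over-addition and keeps the α-centre from enolising until work-up.

Step 9
Reactants: 11 (3R)-3-{[2,4-bis(MOMO)-6-(TIPSO)phenyl]methyl}-6-methylhept-5-en-2-one
Product: 12 triisopropyl{3,5-bis(MOMO)-2-[(R)-lavandulyl]phenoxy}silane
Conditions: Cp2TiMe2, toluene, 70 °C, dark
Reagents that add atoms: dimethyltitanocene, C[Ti](C)(C1C=CC=C1)C1C=CC=C1
Why: Petasis methylenation is non-basic, so the methyl ketone becomes the isopropenyl group without epimerising the adjacent stereocentre.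

Step 10
Reactants: 12 triisopropyl{3,5-bis(MOMO)-2-[(R)-lavandulyl]phenoxy}silane
Product: 14 triisopropyl{3,5-bis(MOMO)-4-prenyl-2-[(R)-lavandulyl]phenoxy}silane, via aryllithium 13 (not isolated)
Conditions: n-BuLi, THF, 0 °C; then CuBr·SMe2 (10 mol%), prenyl bromide, −78 °C to rt
Reagents that add atoms: 1-bromo-3-methylbut-2-ene, CC(C)=CCBr
Why: Directed ortho-metalation goes to the only ring position flanked by two MOM ethers (the future C6), and copper-catalysed alkylation of the aryllithium attaches the prenyl group there.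

Step 11
Reactants: 14 triisopropyl{3,5-bis(MOMO)-4-prenyl-2-[(R)-lavandulyl]phenoxy}silane
Product: 15 3,5-bis(MOMO)-4-prenyl-2-[(R)-lavandulyl]phenol
Conditions: TBAF, AcOH, THF, 0 °C
Reagents that add atoms: none
Why: Buffered fluoride removes the aryl silyl ether selectively and frees the one oxygen (future O1) that has a free ortho position (future C4a).

Step 12
Reactants: 16 phloroglucinol (benzene-1,3,5-triol)
Product: 17 1,3,5-tris(MOMO)benzene
Conditions: MOMCl, i-Pr2NEt, DMF, 0 °C to rt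
Reagents that add atoms: chloromethyl methyl ether, COCCl
Why: Exhaustive O-alkylation gives the symmetric B-ring building block with three ortho-directing acetal groups.

Step 13
Reactants: 17 1,3,5-tris(MOMO)benzene
Product: 19 ethyl (RS)-2-hydroxy-2-[2,4,6-tris(MOMO)phenyl]acetate, via aryllithium 18 (not isolated)
Conditions: n-BuLi, THF, 0 °C; then ethyl glyoxylate (freshly distilled), −78 °C; NH4Cl quench
Reagents that add atoms: ethyl glyoxylate, CCOC(=O)C=O
Why: Directed ortho-metalation between two MOM ethers followed by addition to the aldehyde of the glyoxylate gives the mandelate whose carbinol carbon becomes C2 and whose ester carbon becomes C4.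

Step 14
Reactants: 15 3,5-bis(MOMO)-4-prenyl-2-[(R)-lavandulyl]phenol; 19 ethyl (RS)-2-hydroxy-2-[2,4,6-tris(MOMO)phenyl]acetate
Product: 20 ethyl 2-{3,5-bis(MOMO)-4-prenyl-2-[(R)-lavandulyl]phenoxy}-2-[2,4,6-tris(MOMO)phenyl]acetate (both configurations at the ether carbon)
Conditions: PPh3, DIAD, toluene, 0 °C to rt
Reagents that add atoms: none
Why: Mitsunobu etherification of an α-hydroxy ester with a phenol forms the O1–C2 bond; the configuration at this carbon is irrelevant because it is erased in steps 16 to 18.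

Step 15
Reactants: 20 ethyl 2-{3,5-bis(MOMO)-4-prenyl-2-[(R)-lavandulyl]phenoxy}-2-[2,4,6-tris(MOMO)phenyl]acetate
Product: 21 2-{3,5-bis(MOMO)-4-prenyl-2-[(R)-lavandulyl]phenoxy}-2-[2,4,6-tris(MOMO)phenyl]acetic acid
Conditions: LiOH, THF/MeOH/H2O, rt; then dilute HCl to pH 4 at 0 °C
Reagents that add atoms: lithium hydroxide, [Li+].[OH-]
Why: Ester saponification under conditions that leave MOM ethers and alkenes untouched.

Step 16
Reactants: 21 2-{3,5-bis(MOMO)-4-prenyl-2-[(R)-lavandulyl]phenoxy}-2-[2,4,6-tris(MOMO)phenyl]acetic acid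
Product: 23 4,6-bis(MOMO)-5-prenyl-7-[(R)-lavandulyl]-2-[2,4,6-tris(MOMO)phenyl]-1-benzofuran-3(2H)-one (both C2 epimers), via mixed trifluoroacetic anhydride 22 (not isolated)
Conditions: TFAA, 2,6-di-tert-butyl-4-methylpyridine, CH2Cl2, −20 to 0 °C, argon; used directly
Reagents that add atoms: none
Why: Intramolecular Friedel–Crafts acylation of the aryloxyacetic acid closes the five-membered ring at the only free and strongly activated position, ortho to the ether oxygen, with the base buffering the acid to protect the MOM groups.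

Step 17
Reactants: 23 4,6-bis(MOMO)-5-prenyl-7-[(R)-lavandulyl]-2-[2,4,6-tris(MOMO)phenyl]-1-benzofuran-3(2H)-one
Product: 24 2-(iodomethyl)-4,6-bis(MOMO)-5-prenyl-7-[(R)-lavandulyl]-2-[2,4,6-tris(MOMO)phenyl]-1-benzofuran-3(2H)-one (both C2 epimers)
Conditions: NaH, THF, 0 °C; CH2I2 (excess), 0 to 40 °C
Reagents that add atoms: diiodomethane, ICI
Why: C-alkylation of the stabilised ketone enolate with diiodomethane, the usual way to make substrates for this ring expansion, installs the one-carbon unit on a quaternary C2 whose configuration does not matter.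

Step 18
Reactants: 24 2-(iodomethyl)-4,6-bis(MOMO)-5-prenyl-7-[(R)-lavandulyl]-2-[2,4,6-tris(MOMO)phenyl]-1-benzofuran-3(2H)-one
Product: 28 (2RS)-5,7-bis(MOMO)-6-prenyl-8-[(R)-lavandulyl]-2-[2,4,6-tris(MOMO)phenyl]-2,3-dihydro-4H-chromen-4-one (pair of C2 epimers), via primary alkyl radical 25 (not isolated), via cyclopropyloxyl radical 26 (not isolated), via ring-enlarged benzylic radical 27 (not isolated)
Conditions: Bu3SnH (slow addition), AIBN (cat.), benzene, 80 °C
Reagents that add atoms: none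
Why: Dowd–Beckwith ring expansion: Bu3Sn• abstracts iodine from 24, the primary radical 25 adds 3-exo-trig to the ketone carbonyl to give the cyclopropane-fused alkoxyl radical 26, and β-scission of the ring-fusion bond (the former C2–C(=O) bond) gives the six-membered radical 27, which takes hydrogen from the stannane. The closest known reaction type is the one-carbon ring expansion of α-(halomethyl) cyclic ketones and β-keto esters, a net 1,2-acyl shift. The pyranone ring is not closed by a cyclisation of its own: the three-membered ring closes 3-exo-trig and the five-membered ring O1–C2–C4–C4a–C8a opens into the six-membered ring O1–C2–C3–C4–C4a–C8a, the iodomethyl carbon becoming C3. The new stereocentre C2 arises by hydrogen transfer to the planar radical 27 with no controlling element, so both C2 epimers are expected and C2 is fixed in step 19. The step needs the rearrangement to outrun direct reduction of 25 and a 1,2-aryl shift: slow stannane addition keeps the hydrogen donor dilute, the fragmentation is driven because 27 is benzylic and bears the ring oxygen, and ipso attack on the di-ortho-substituted, electron-rich B ring is hindered.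

Step 19
Reactants: 28 (2RS)-5,7-bis(MOMO)-6-prenyl-8-[(R)-lavandulyl]-2-[2,4,6-tris(MOMO)phenyl]-2,3-dihydro-4H-chromen-4-one
Product: 29 (2S)-5,7-bis(MOMO)-6-prenyl-8-[(R)-lavandulyl]-2-[2,4,6-tris(MOMO)phenyl]-2,3-dihydro-4H-chromen-4-one
Conditions: RuCl(p-cymene)[(R,R)-TsDPEN] (2 mol%), HCO2H/Et3N (5:2), EtOAc, rt, stopped near half conversion; chromatography
Reagents that add atoms: none
Why: Noyori–Ikariya asymmetric transfer hydrogenation used as a kinetic resolution: by the usual sense of this catalyst for aryl ketones, the (R,R) ligand should reduce the (2R)-epimer much faster (to the 2,4-cis alcohol), so the (2S)-ketone is recovered and C2 is thereby selected.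

Step 20
Reactants: 29 (2S)-5,7-bis(MOMO)-6-prenyl-8-[(R)-lavandulyl]-2-[2,4,6-tris(MOMO)phenyl]-2,3-dihydro-4H-chromen-4-one
Product: 30 (2S)-5,7-dihydroxy-6-prenyl-8-[(R)-lavandulyl]-2-(2,4,6-trihydroxyphenyl)-2,3-dihydro-4H-chromen-4-one (CNP0163831.1)
Conditions: HCl (about 1.5 M) in MeOH, 40 °C
Reagents that add atoms: none
Why: Acid-catalysed acetal exchange with methanol removes all five MOM groups, the solvent trapping the formaldehyde unit, at a temperature chosen to spare C2 and the prenyl groups.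

**Compound list**

1 | 2,4,6-trihydroxybenzaldehyde | O=Cc1c(O)cc(O)cc1O | starting material
2 | 2-hydroxy-4,6-bis(methoxymethoxy)benzaldehyde | O=Cc1c(O)cc(OCOC)cc1OCOC | intermediate
3 | 2,4-bis(methoxymethoxy)-6-(triisopropylsilyloxy)benzaldehyde | O=Cc1c(O[Si](C(C)C)(C(C)C)C(C)C)cc(OCOC)cc1OCOC | intermediate
4 | benzyl (E)-3-[2,4-bis(methoxymethoxy)-6-(triisopropylsilyloxy)phenyl]prop-2-enoate | O=C(OCc1ccccc1)/C=C/c1c(O[Si](C(C)C)(C(C)C)C(C)C)cc(OCOC)cc1OCOC | intermediate
5 | 3-[2,4-bis(methoxymethoxy)-6-(triisopropylsilyloxy)phenyl]propanoic acid | OC(=O)CCc1c(O[Si](C(C)C)(C(C)C)C(C)C)cc(OCOC)cc1OCOC | intermediate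
6 | (R)-4-benzyl-1,3-oxazolidin-2-one | O=C1N[C@H](Cc2ccccc2)CO1 | starting material
7 | mixed anhydride of 5 with pivalic acid | CC(C)(C)C(=O)OC(=O)CCc1c(O[Si](C(C)C)(C(C)C)C(C)C)cc(OCOC)cc1OCOC | intermediate
8 | (R)-4-benzyl-3-{3-[2,4-bis(methoxymethoxy)-6-(triisopropylsilyloxy)phenyl]propanoyl}-1,3-oxazolidin-2-one | O=C(CCc1c(O[Si](C(C)C)(C(C)C)C(C)C)cc(OCOC)cc1OCOC)N1[C@H](Cc2ccccc2)COC1=O | intermediate
9 | (R)-4-benzyl-3-[(2R)-2-{[2,4-bis(methoxymethoxy)-6-(triisopropylsilyloxy)phenyl]methyl}-5-methylhex-4-enoyl]-1,3-oxazolidin-2-one | CC(C)=CC[C@H](Cc1c(O[Si](C(C)C)(C(C)C)C(C)C)cc(OCOC)cc1OCOC)C(=O)N1[C@H](Cc2ccccc2)COC1=O | intermediate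
10 | (2R)-2-{[2,4-bis(methoxymethoxy)-6-(triisopropylsilyloxy)phenyl]methyl}-N-methoxy-N,5-dimethylhex-4-enamide | CC(C)=CC[C@H](Cc1c(O[Si](C(C)C)(C(C)C)C(C)C)cc(OCOC)cc1OCOC)C(=O)N(C)OC | intermediate
11 | (3R)-3-{[2,4-bis(methoxymethoxy)-6-(triisopropylsilyloxy)phenyl]methyl}-6-methylhept-5-en-2-one | CC(C)=CC[C@H](Cc1c(O[Si](C(C)C)(C(C)C)C(C)C)cc(OCOC)cc1OCOC)C(C)=O | intermediate
12 | triisopropyl{3,5-bis(methoxymethoxy)-2-[(2R)-5-methyl-2-(prop-1-en-2-yl)hex-4-en-1-yl]phenoxy}silane | C=C(C)[C@H](CC=C(C)C)Cc1c(O[Si](C(C)C)(C(C)C)C(C)C)cc(OCOC)cc1OCOC | intermediate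
13 | 4-lithio derivative of 12 (lithium between the two MOM ethers) | C=C(C)[C@H](CC=C(C)C)Cc1c(O[Si](C(C)C)(C(C)C)C(C)C)cc(OCOC)c([Li])c1OCOC | intermediate
14 | triisopropyl{3,5-bis(methoxymethoxy)-4-(3-methylbut-2-en-1-yl)-2-[(2R)-5-methyl-2-(prop-1-en-2-yl)hex-4-en-1-yl]phenoxy}silane | C=C(C)[C@H](CC=C(C)C)Cc1c(O[Si](C(C)C)(C(C)C)C(C)C)cc(OCOC)c(CC=C(C)C)c1OCOC | intermediate
15 | 3,5-bis(methoxymethoxy)-4-(3-methylbut-2-en-1-yl)-2-[(2R)-5-methyl-2-(prop-1-en-2-yl)hex-4-en-1-yl]phenol | C=C(C)[C@H](CC=C(C)C)Cc1c(O)cc(OCOC)c(CC=C(C)C)c1OCOC | intermediate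
16 | phloroglucinol | Oc1cc(O)cc(O)c1 | starting material
17 | 1,3,5-tris(methoxymethoxy)benzene | COCOc1cc(OCOC)cc(OCOC)c1 | intermediate
18 | [2,4,6-tris(methoxymethoxy)phenyl]lithium | [Li]c1c(OCOC)cc(OCOC)cc1OCOC | intermediate
19 | ethyl (RS)-2-hydroxy-2-[2,4,6-tris(methoxymethoxy)phenyl]acetate | CCOC(=O)C(O)c1c(OCOC)cc(OCOC)cc1OCOC | intermediate
20 | ethyl 2-{3,5-bis(methoxymethoxy)-4-prenyl-2-[(R)-lavandulyl]phenoxy}-2-[2,4,6-tris(methoxymethoxy)phenyl]acetate, both configurations at the ether carbon | C=C(C)[C@H](CC=C(C)C)Cc1c(OC(C(=O)OCC)c2c(OCOC)cc(OCOC)cc2OCOC)cc(OCOC)c(CC=C(C)C)c1OCOC | intermediate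
21 | 2-{3,5-bis(methoxymethoxy)-4-prenyl-2-[(R)-lavandulyl]phenoxy}-2-[2,4,6-tris(methoxymethoxy)phenyl]acetic acid | C=C(C)[C@H](CC=C(C)C)Cc1c(OC(C(=O)O)c2c(OCOC)cc(OCOC)cc2OCOC)cc(OCOC)c(CC=C(C)C)c1OCOC | intermediate
22 | mixed anhydride of 21 with trifluoroacetic acid | C=C(C)[C@H](CC=C(C)C)Cc1c(OC(C(=O)OC(=O)C(F)(F)F)c2c(OCOC)cc(OCOC)cc2OCOC)cc(OCOC)c(CC=C(C)C)c1OCOC | intermediate
23 | 4,6-bis(methoxymethoxy)-5-prenyl-7-[(R)-lavandulyl]-2-[2,4,6-tris(methoxymethoxy)phenyl]-1-benzofuran-3(2H)-one, both C2 epimers | C=C(C)[C@H](CC=C(C)C)Cc1c2OC(c3c(OCOC)cc(OCOC)cc3OCOC)C(=O)c2c(OCOC)c(CC=C(C)C)c1OCOC | intermediate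
24 | 2-(iodomethyl)-4,6-bis(methoxymethoxy)-5-prenyl-7-[(R)-lavandulyl]-2-[2,4,6-tris(methoxymethoxy)phenyl]-1-benzofuran-3(2H)-one, both C2 epimers | C=C(C)[C@H](CC=C(C)C)Cc1c2OC(CI)(c3c(OCOC)cc(OCOC)cc3OCOC)C(=O)c2c(OCOC)c(CC=C(C)C)c1OCOC | intermediate
25 | primary alkyl radical from 24 (CH2• on C2 of the benzofuranone) | C=C(C)[C@H](CC=C(C)C)Cc1c2OC([CH2])(c3c(OCOC)cc(OCOC)cc3OCOC)C(=O)c2c(OCOC)c(CC=C(C)C)c1OCOC | intermediate
26 | cyclopropane-fused alkoxyl radical (C2 and C3 of the benzofuranone bridged by CH2, O• on C3) | C=C(C)[C@H](CC=C(C)C)Cc1c2OC3(c4c(OCOC)cc(OCOC)cc4OCOC)CC3([O])c2c(OCOC)c(CC=C(C)C)c1OCOC | intermediate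
27 | ring-enlarged chroman-4-on-2-yl radical | C=C(C)[C@H](CC=C(C)C)Cc1c2O[C](c3c(OCOC)cc(OCOC)cc3OCOC)CC(=O)c2c(OCOC)c(CC=C(C)C)c1OCOC | intermediate
28 | (2RS)-5,7-bis(methoxymethoxy)-6-prenyl-8-[(R)-lavandulyl]-2-[2,4,6-tris(methoxymethoxy)phenyl]-2,3-dihydro-4H-chromen-4-one, pair of C2 epimers | C=C(C)[C@H](CC=C(C)C)Cc1c2OC(c3c(OCOC)cc(OCOC)cc3OCOC)CC(=O)c2c(OCOC)c(CC=C(C)C)c1OCOC | intermediate
29 | (2S)-5,7-bis(methoxymethoxy)-6-prenyl-8-[(R)-lavandulyl]-2-[2,4,6-tris(methoxymethoxy)phenyl]-2,3-dihydro-4H-chromen-4-one | C=C(C)[C@H](CC=C(C)C)Cc1c2O[C@H](c3c(OCOC)cc(OCOC)cc3OCOC)CC(=O)c2c(OCOC)c(CC=C(C)C)c1OCOC | intermediate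
30 | (2S)-5,7-dihydroxy-6-(3-methylbut-2-en-1-yl)-8-[(2R)-5-methyl-2-(prop-1-en-2-yl)hex-4-en-1-yl]-2-(2,4,6-trihydroxyphenyl)-2,3-dihydro-4H-chromen-4-one | C=C(C)[C@H](CC=C(C)C)Cc1c(O)c(CC=C(C)C)c(O)c2c1O[C@H](c1c(O)cc(O)cc1O)CC2=O | target

**Count and risks**

Total steps: 20. Longest linear sequence: 18 (steps 1–11, then 14–20); steps 12–13 form the B-ring branch.

Three steps most likely to fail:

1. Step 18. The primary radical may be reduced before the acyl shift, or the B-ring aryl group may migrate instead of the acyl group. The fallback sets out from 24 and returns at 28, replacing the radical chain by a two-electron sequence. Iodine–lithium exchange with t-BuLi (Et2O/pentane, −100 °C) lets the primary alkyllithium add to the neighbouring ketone, which after a cold quench gives the cis-fused cyclopropanol of the benzofuranone F1. Catalytic NaOMe in MeOH/THF at 0 °C should then open the cyclopropoxide toward the benzylic, oxygen-bearing carbon (homoenolate protonation) and give 28.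

2. Step 17. The ambident enolate may alkylate on oxygen, or the crowded quaternary centre may not form. The fallback sets out from 23 and returns at 24. An aldol reaction with aqueous formaldehyde (cat. NaHCO3, THF, rt), which is reversible at oxygen and so should funnel to the C-adduct, gives the 2-(hydroxymethyl)benzofuranone F2. Appel iodination (PPh3, I2, imidazole, toluene, 60 °C) then converts it into 24.

3. Step 14. Displacement at the hindered benzylic carbinol may be slow, with the reduced azodicarboxylate being alkylated instead of the phenol. The fallback sets out from 19 and returns at 20, forming the ether bond by carbene O–H insertion. Dess–Martin oxidation of 19 gives ethyl 2-oxo-2-[2,4,6-tris(MOMO)phenyl]acetate F3. Condensation with tosylhydrazide gives the tosylhydrazone F4, and DBU converts it into ethyl 2-diazo-2-[2,4,6-tris(MOMO)phenyl]acetate F5. Rh2(OAc)4-catalysed insertion of the carbenoid into the O–H bond of phenol 15 (phenol in excess, slow addition of the diazo ester) then gives 20.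

**Further compounds**

F1 | step 18 | cyclopropanol from 24: C2 and C3 of the benzofuranone bridged by CH2, OH on C3, cis-fused | C=C(C)[C@H](CC=C(C)C)Cc1c2OC3(c4c(OCOC)cc(OCOC)cc4OCOC)CC3(O)c2c(OCOC)c(CC=C(C)C)c1OCOC
F2 | step 17 | 2-(hydroxymethyl)-4,6-bis(methoxymethoxy)-5-prenyl-7-[(R)-lavandulyl]-2-[2,4,6-tris(methoxymethoxy)phenyl]-1-benzofuran-3(2H)-one | C=C(C)[C@H](CC=C(C)C)Cc1c2OC(CO)(c3c(OCOC)cc(OCOC)cc3OCOC)C(=O)c2c(OCOC)c(CC=C(C)C)c1OCOC
F3 | step 14 | ethyl 2-oxo-2-[2,4,6-tris(methoxymethoxy)phenyl]acetate | CCOC(=O)C(=O)c1c(OCOC)cc(OCOC)cc1OCOC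
F4 | step 14 | ethyl 2-(tosylhydrazono)-2-[2,4,6-tris(methoxymethoxy)phenyl]acetate | CCOC(=O)C(=NNS(=O)(=O)c1ccc(C)cc1)c1c(OCOC)cc(OCOC)cc1OCOC
F5 | step 14 | ethyl 2-diazo-2-[2,4,6-tris(methoxymethoxy)phenyl]acetate | CCOC(=O)C(=[N+]=[N-])c1c(OCOC)cc(OCOC)cc1OCOC
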